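**Retrosynthetic overview**
1. Feature: in the 3,7-dimethylocta-1,6-diene chain, C2 and C6 are both alkene CH carbons joined through C3, C4 and C5. Bonding C2 to C6 gives a cyclopentene whose ring bonds are the vinyl and prenyl arms and on which O3 and O4 are simply cis.
2. Target ⇒ 3-O-acetyl and 4-O-(p-coumaroyl) ester disconnections ⇒ (3R,4S)-3,7-dimethylocta-1,6-diene-3,4-diol ⇒ its acetonide.
3. Key disconnection: C1=C2 and C6=C7 by ring-opening cross-metathesis of the cis-fused cyclopentene acetonide with isobutylene (the carbocycle is opened, no ring is closed).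
4. Cyclopentene acetonide ⇒ (1R,5S)-1-methylcyclopent-2-ene-1,5-diol ⇒ selenide opening and selenoxide elimination of the cis-epoxy alcohol ⇒ hydroxyl-directed epoxidation of (S)-2-methylcyclopent-2-en-1-ol ⇒ CBS reduction of 2-methylcyclopent-2-en-1-one.
5. Ring order: the cyclopentene is present from the start, the dioxolane is closed onto it in step 5, the carbocycle is opened in step 6 and the dioxolane is removed in step 7; the benzene ring comes with p-coumaric acid.

Key step: step 6

Remark: locants C1–C7, O3 and O4 are those of the octadiene chain of the target, which is read as (3R,4S); the (R)-CBS catalyst is taken to give the (S)-carbinol, with the methyl-bearing alkenyl arm acting as the large group.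

**Route**

Step 1
Reactants: 1 2-methylcyclopent-2-en-1-one
Product: 2 (S)-2-methylcyclopent-2-en-1-ol
Conditions: (R)-2-methyl-CBS-oxazaborolidine (10 mol%), BH3·SMe2 (0.7 equiv), THF, −20 °C; MeOH quench
Reagents that add atoms: none
Why: Corey–Bakshi–Shibata reduction of an α-substituted cyclic enone: the ketone binds the catalyst boron anti to its larger methyl-bearing alkenyl arm and the coordinated borane delivers hydride to one carbonyl face only, which sets the carbinol carbon as S (it becomes C4 of the target).

Step 2
Reactants: 2 (S)-2-methylcyclopent-2-en-1-ol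
Product: 3 (1S,2S,5R)-1-methyl-6-oxabicyclo[3.1.0]hexan-2-ol (epoxide oxygen cis to the hydroxyl)
Conditions: VO(acac)2 (2 mol%), t-BuOOH (1.5 equiv, decane), CH2Cl2, 0 °C to rt
Reagents that add atoms: tert-butyl hydroperoxide, CC(C)(C)OO
Why: Hydroxyl-directed vanadium-catalysed epoxidation of a cyclic allylic alcohol: the peroxide oxygen is delivered within the vanadate ester to the alkene face that carries the hydroxyl, so the new tertiary C–O bond (the future C3–O3) is set cis to the existing carbinol.

Step 3
Reactants: 3 (1S,2S,5R)-1-methyl-6-oxabicyclo[3.1.0]hexan-2-ol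
Product: 4 (1S,2S,3S)-2-methyl-3-(phenylselanyl)cyclopentane-1,2-diol (hydroxyls cis to each other, PhSe trans to both)
Conditions: PhSeSePh (0.55 equiv), NaBH4 (1.2 equiv), EtOH, 0 °C to 60 °C
Reagents that add atoms: diphenyl diselenide, c1ccc(cc1)[Se][Se]c1ccccc1
Why: SN2 opening of the epoxide by phenylselenide at the less substituted ring carbon with inversion there (first half of the selenium route from epoxides to allylic alcohols); the tertiary C–O bond is not broken and keeps its configuration, and a Payne shift is excluded because the hydroxyl is cis to the epoxide oxygen.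

Step 4
Reactants: 4 (1S,2S,3S)-2-methyl-3-(phenylselanyl)cyclopentane-1,2-diol
Product: 6 (1R,5S)-1-methylcyclopent-2-ene-1,5-diol, via selenoxide 5 (not isolated)
Conditions: 30% aq. H2O2 (3 equiv), pyridine (2 equiv), CH2Cl2, 0 °C to rt
Reagents that add atoms: none
Why: Oxidation to the selenoxide and its syn-elimination (selenoxide elimination): the selenium-bearing carbon has hydrogen only on its CH2 neighbour, the other neighbour being the fully substituted carbinol carbon, so the alkene can form only away from the diol and both stereocenters stay untouched.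

Step 5
Reactants: 6 (1R,5S)-1-methylcyclopent-2-ene-1,5-diol
Product: 7 (3aS,6aR)-2,2,6a-trimethyl-3a,6a-dihydro-4H-cyclopenta[d][1,3]dioxole, the acetonide of 6 (cis-fused; ring alkene next to the methyl-bearing fusion carbon)
Conditions: 2,2-dimethoxypropane (3 equiv), PPTS (5 mol%), CH2Cl2, rt
Reagents that add atoms: 2,2-dimethoxypropane, COC(C)(C)OC
Why: Acid-catalysed acetal exchange (acetonide formation), easy for a cis-1,2-diol on a five-membered ring and not possible for a trans one, so it also confirms the relative configuration; no stereocenter is formed.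

Step 6
Reactants: 7 acetonide of (1R,5S)-1-methylcyclopent-2-ene-1,5-diol; 8 isobutylene (2-methylpropene)
Product: 9 (4R,5S)-2,2,4-trimethyl-5-(3-methylbut-2-en-1-yl)-4-vinyl-1,3-dioxolane, the acetonide of (3R,4S)-3,7-dimethylocta-1,6-diene-3,4-diol
Conditions: RuCl2(=CHPh)(PCy3)(H2IMes) (second-generation Grubbs catalyst, 5 mol%), neat isobutylene (ca. 100 equiv, 0.1 M), sealed tube, 25 °C; ethyl vinyl ether at −20 °C before venting
Reagents that add atoms: none
Why: Proposed new method: the ruthenium methylidene or isopropylidene formed from isobutylene should add across the ring alkene C2=C6, the ruthenacyclobutane should cyclorevert with opening of the carbocycle, and a second isobutylene should cap the new alkylidene, so that exactly one CH2 and one CMe2 are added and all atoms of 7 and 8 end up in 9. The closest known reaction types are ring-opening cross-metathesis of cyclic alkenes with acyclic partners and cross-metathesis of terminal alkenes with neat isobutylene to give prenyl ends, and the reverse process, ring closure of 1,6-dienes of the linalool type with loss of isobutylene, is facile with the same catalysts, so the metallacycles are accessible and only the position of the equilibrium is in question. No ring is closed (one carbocycle is opened) and no stereocenter is formed; C3 and C4 are not involved and stay R and S inside the dioxolane. The step needs CH2 on C2 and CMe2 on C6: the fully substituted C3 beside C2 blocks the crowded metallacycle that would lead to a C2=CMe2 alkene, whereas C6, which has only a CH2 neighbour, behaves as an ordinary terminal-alkene end and is converted into the trisubstituted alkene even if it is first capped by CH2, so both catalytic cycles converge on the same isomer. Ring opening of a cyclopentene is close to thermoneutral in free energy, so it is driven by mass action of neat isobutylene in a closed vessel, helped by the strain of the cis-fused bicycle, and the catalyst is destroyed before the isobutylene is vented so that 9 cannot close back to 7. The product should not oligomerise, because a vinyl group on a quaternary carbon and a trisubstituted alkene are both poor metathesis partners.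

Step 7
Reactants: 9 acetonide of (3R,4S)-3,7-dimethylocta-1,6-diene-3,4-diol
Product: 10 (3R,4S)-3,7-dimethylocta-1,6-diene-3,4-diol
Conditions: AcOH/H2O (4:1), 40 °C
Reagents that add atoms: none
Why: Acid-catalysed hydrolysis of the dioxolane through the oxocarbenium ion at the acetal carbon, so that neither the C3–O nor the C4–O bond is broken and both configurations are kept; weak acid at moderate temperature should leave the tertiary allylic alcohol and the trisubstituted alkene alone.

Step 8
Reactants: 11 p-coumaric acid, (E)-3-(4-hydroxyphenyl)prop-2-enoic acid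
Product: 13 (E)-3-[4-(tert-butyldimethylsilyloxy)phenyl]prop-2-enoic acid, via bis-silyl derivative 12 (not isolated)
Conditions: TBSCl (2.4 equiv), imidazole (5 equiv), DMF, rt; then AcOH/THF/H2O (3:1:1), rt
Reagents that add atoms: tert-butyldimethylsilyl chloride, CC(C)(C)[Si](C)(C)Cl
Why: Silylation of the phenol and the acid followed by selective hydrolysis of the far more labile silyl ester (protecting-group chemistry), which leaves the aryl silyl ether and the E-alkene in place.

Step 9
Reactants: 10 (3R,4S)-3,7-dimethylocta-1,6-diene-3,4-diol; 13 (E)-3-[4-(tert-butyldimethylsilyloxy)phenyl]prop-2-enoic acid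
Product: 14 (3R,4S)-3-hydroxy-3,7-dimethylocta-1,6-dien-4-yl (E)-3-[4-(tert-butyldimethylsilyloxy)phenyl]prop-2-enoate
Conditions: EDC·HCl (1.5 equiv), DMAP (0.3 equiv), CH2Cl2, 0 °C to rt
Reagents that add atoms: none
Why: Steglich esterification (carbodiimide activation, DMAP as acyl-transfer catalyst): the secondary C4 hydroxyl is acylated while the tertiary C3 hydroxyl is too hindered to react at room temperature, and the C4–O bond is not broken, so C4 keeps its configuration.

Step 10
Reactants: 14 the C4 mono-ester
Product: 15 (3R,4S)-3-acetoxy-3,7-dimethylocta-1,6-dien-4-yl (E)-3-[4-(tert-butyldimethylsilyloxy)phenyl]prop-2-enoate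
Conditions: Ac2O (5 equiv), Et3N (6 equiv), DMAP (1 equiv), CH2Cl2, rt to 35 °C
Reagents that add atoms: acetic anhydride, CC(=O)OC(C)=O
Why: DMAP-catalysed acylation with acetic anhydride, the standard way to acetylate tertiary allylic alcohols of the linalool type; with O4 already acylated the acetyl group can only go to O3, and no C–O bond at a stereocenter is broken.

Step 11
Reactants: 15 the silyl-protected diester
Product: 16 (3R,4S)-3-acetoxy-3,7-dimethylocta-1,6-dien-4-yl (E)-3-(4-hydroxyphenyl)prop-2-enoate, the target
Conditions: Bu4NF (1.1 equiv), AcOH (1.2 equiv), THF, 0 °C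
Reagents that add atoms: none
Why: Fluoride-induced cleavage of the aryl silyl ether (desilylation), fast at 0 °C; acetic acid buffers the phenoxide so that neither ester should be transesterified or hydrolysed.

**Compound list**
1 | 2-methylcyclopent-2-en-1-one | CC1=CCCC1=O | starting material
2 | (S)-2-methylcyclopent-2-en-1-ol | CC1=CCC[C@@H]1O | intermediate
3 | (1S,2S,5R)-1-methyl-6-oxabicyclo[3.1.0]hexan-2-ol | C[C@@]12O[C@@H]1CC[C@@H]2O | intermediate
4 | (1S,2S,3S)-2-methyl-3-(phenylselanyl)cyclopentane-1,2-diol | C[C@@]1(O)[C@@H]([Se]c2ccccc2)CC[C@@H]1O | intermediate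
5 | (1S,2S,3S)-2-methyl-3-(phenylseleninyl)cyclopentane-1,2-diol, selenoxide of 4, either configuration at Se (not isolated) | C[C@@]1(O)[C@@H]([Se](=O)c2ccccc2)CC[C@@H]1O | intermediate
6 | (1R,5S)-1-methylcyclopent-2-ene-1,5-diol | C[C@@]1(O)C=CC[C@@H]1O | intermediate
7 | (3aS,6aR)-2,2,6a-trimethyl-3a,6a-dihydro-4H-cyclopenta[d][1,3]dioxole (acetonide of 6) | C[C@@]12C=CC[C@@H]1OC(C)(C)O2 | intermediate
8 | isobutylene (2-methylpropene) | CC(C)=C | starting material
9 | (4R,5S)-2,2,4-trimethyl-5-(3-methylbut-2-en-1-yl)-4-vinyl-1,3-dioxolane (acetonide of 10) | C=C[C@@]1(C)OC(C)(C)O[C@H]1CC=C(C)C | intermediate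
10 | (3R,4S)-3,7-dimethylocta-1,6-diene-3,4-diol | C=C[C@@](C)(O)[C@H](CC=C(C)C)O | intermediate
11 | p-coumaric acid | O=C(O)/C=C/c1ccc(O)cc1 | starting material
12 | tert-butyldimethylsilyl (E)-3-[4-(tert-butyldimethylsilyloxy)phenyl]prop-2-enoate (not isolated) | CC(C)(C)[Si](C)(C)OC(=O)/C=C/c1ccc(O[Si](C)(C)C(C)(C)C)cc1 | intermediate
13 | (E)-3-[4-(tert-butyldimethylsilyloxy)phenyl]prop-2-enoic acid | O=C(O)/C=C/c1ccc(O[Si](C)(C)C(C)(C)C)cc1 | intermediate
14 | (3R,4S)-3-hydroxy-3,7-dimethylocta-1,6-dien-4-yl (E)-3-[4-(tert-butyldimethylsilyloxy)phenyl]prop-2-enoate | C=C[C@@](C)(O)[C@H](CC=C(C)C)OC(=O)/C=C/c1ccc(O[Si](C)(C)C(C)(C)C)cc1 | intermediate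
15 | (3R,4S)-3-acetoxy-3,7-dimethylocta-1,6-dien-4-yl (E)-3-[4-(tert-butyldimethylsilyloxy)phenyl]prop-2-enoate | C=C[C@@](C)(OC(C)=O)[C@H](CC=C(C)C)OC(=O)/C=C/c1ccc(O[Si](C)(C)C(C)(C)C)cc1 | intermediate
16 | (3R,4S)-3-acetoxy-3,7-dimethylocta-1,6-dien-4-yl (E)-3-(4-hydroxyphenyl)prop-2-enoate | C=C[C@@](C)(OC(C)=O)[C@H](CC=C(C)C)OC(=O)/C=C/c1ccc(O)cc1 | target

**Step count**
Total: 11 steps. Longest linear sequence: 10 steps (1 to 16 through steps 1–7 and 9–11); step 8 is the one-step side branch.

**Steps most likely to fail**

Step 6. The ring-opening equilibrium may stay on the side of the bicycle, the diene may close back as isobutylene is lost, turnover at the alkene next to the quaternary carbon may be slow, or opened ends may couple to oligomers instead of being capped. The fallback uses known chemistry and sets out from 7. Ozonolysis (O3, CH2Cl2, −78 °C) gives the secondary ozonide F1, which is reduced in the same flask with Me2S to the dialdehyde F2. One equivalent of isopropylidenetriphenylphosphorane (isopropyltriphenylphosphonium iodide, n-BuLi, THF, −78 °C) should olefinate only the unhindered CH2–CHO group, since the other aldehyde sits on the quaternary carbon; this gives the prenyl aldehyde F3. Methylenetriphenylphosphorane (THF, 0 °C) then turns the hindered aldehyde into the vinyl group, and the route is rejoined at 9. The aldehyde on C3 has no α-hydrogen, so neither stereocenter can epimerise.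

Step 10. Acylation of the tertiary hydroxyl beside the large C4 ester may be slow, which gives time for base-mediated migration of the coumaroyl group to O3 or for ionisation at the tertiary allylic carbon under forcing. The fallback changes the order of the two acylations and sets out from 10. TESCl and imidazole (CH2Cl2, 0 °C) should silylate only the secondary hydroxyl to give the silyl ether F4. Ac2O/Et3N/DMAP then acetylates O3 with nothing able to migrate, giving the silyl ether acetate F5. HF·pyridine (THF/pyridine, 0 °C) removes the silyl group to give the hydroxy acetate F6, which is esterified at once with 13 (EDC·HCl, DMAP, CH2Cl2, 0 °C), and the route is rejoined at 15.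

Step 7. Acid may ionise the tertiary allylic C3–O bond (allylic transposition, elimination or cyclisation onto the prenyl alkene) or add to the trisubstituted alkene while the acetal is being hydrolysed. The fallback carries the diol through the ring opening as a base-labile carbonate and sets out from 6. 1,1'-Carbonyldiimidazole (CH2Cl2, rt) gives the cyclic carbonate F7. Ring opening with isobutylene 8 under the conditions of step 6 gives the diene carbonate F8; this stage relies on the same untested metathesis as step 6. K2CO3 in MeOH (rt) removes the carbonate, and the route is rejoined at 10.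

**Further compounds**
F1 | step 6 | secondary ozonide of 7 (1,2,4-trioxolane bridging the two former alkene carbons, mixture of diastereomers at these carbons) | C[C@@]12C3OOC(O3)C[C@@H]1OC(C)(C)O2
F2 | step 6 | (4S,5S)-2,2,4-trimethyl-5-(2-oxoethyl)-1,3-dioxolane-4-carbaldehyde | O=C[C@@]1(C)OC(C)(C)O[C@H]1CC=O
F3 | step 6 | (4S,5S)-2,2,4-trimethyl-5-(3-methylbut-2-en-1-yl)-1,3-dioxolane-4-carbaldehyde | O=C[C@@]1(C)OC(C)(C)O[C@H]1CC=C(C)C
F4 | step 10 | (3R,4S)-3,7-dimethyl-4-[(triethylsilyl)oxy]octa-1,6-dien-3-ol | C=C[C@@](C)(O)[C@H](CC=C(C)C)O[Si](CC)(CC)CC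
F5 | step 10 | (3R,4S)-3,7-dimethyl-4-[(triethylsilyl)oxy]octa-1,6-dien-3-yl acetate | C=C[C@@](C)(OC(C)=O)[C@H](CC=C(C)C)O[Si](CC)(CC)CC
F6 | step 10 | (3R,4S)-4-hydroxy-3,7-dimethylocta-1,6-dien-3-yl acetate | C=C[C@@](C)(OC(C)=O)[C@H](CC=C(C)C)O
F7 | step 7 | cyclic carbonate of (1R,5S)-1-methylcyclopent-2-ene-1,5-diol, (3aS,6aR)-6a-methyl-3a,6a-dihydro-4H-cyclopenta[d][1,3]dioxol-2-one | C[C@@]12C=CC[C@@H]1OC(=O)O2
F8 | step 7 | (4R,5S)-4-methyl-5-(3-methylbut-2-en-1-yl)-4-vinyl-1,3-dioxolan-2-one | C=C[C@@]1(C)OC(=O)O[C@H]1CC=C(C)C
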